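All runs were generated by integration from invented constants.

If each L spends one G, the flask north-west, with 0.250 M of G on 1.5 M of Z, holds L under a G ceiling of 16.7 %, the charged [G] over the charged [Z]. G is then the limiting reagent there, and the same ratio gives north-east a ceiling of 70.0 %.

| flask | Z | G | remark | time |
|---|---|---|---|---|
| winter | 1.5 M | 0.30 M | run made earlier |  |
| summer | 1.5 M | 1.2 M | run made earlier |  |
| north-west | 1.5 M | 0.250 M |  | 25 min |
| north-east | 1.5 M | 1.05 M |  | 6.0 min |

| run | time / min | L / % |
|---|---|---|
| winter | 0.250 | 0.6 |
| winter | 0.417 | 1.0 |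
| winter | 0.833 | 3.4 |
| winter | 1.50 | 4.0 |
| winter | 3.00 | 9.2 |
| summer | 0.667 | 7.5 |
| summer | 1.33 | 14.3 |
| summer | 2.00 | 21.8 |
| summer | 2.50 | 25.7 |
| summer | 3.00 | 28.0 |

(scatter of a reading: 0.5 percentage points)

- the flask that ends with the higher amount of L, in percent of the Z charged, or "neither" when 2 percentage points or less lies between them (north-west / north-east / neither)
- final L, as a percentage of the Z charged, in north-west
- final L, as a percentage of the Z charged, in north-east



But winter and summer stand at 9.2 % and 28.0 % after 3.00 min, below their ceilings, so these readings give a speed and not a ceiling. We therefore integrate rate = k[Z][G] with one G spent per L: k·t·([Z] − [G]) = ln([G]([Z] − x)/([Z]([G] − x))), where [Z] and [G] are the charges and x is the [L] made. The last readings give k = 0.144 L mol⁻¹ min⁻¹ in winter and 0.114 L mol⁻¹ min⁻¹ in summer. These two readings differ, so we use each for the flask nearer it in [G]. Our reckoning puts north-west at 16.5 %, nearly all of its ceiling, and north-east at 38.1 %, which is higher.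

The forecast says neither, with 46 % in north-west and 46 % in north-east, on the ground “Treating G as an unconsumed catalyst”. We differ on the winner and on north-west, where its figure stands above our ceiling.

The flask gives north-east ahead, with 16.5 % in north-west and 41.2 % in north-east.

    Q → L (k = 0.00730 s⁻¹)
    Z + G ⇌ Q (K = 0.610 L mol⁻¹, k = 0.0610 L mol⁻¹ s⁻¹)

In north-west, Z + G gave Q and Q gave L while G fell to 0.539 % of its charge by 25.0 min, with L at 16.5 % against the ceiling of 16.7 %. In north-east, the same two steps were still running at 6.00 min, with G at 28.6 % of its charge, Q at 8.75 % of the Z charged and L at 41.2 %, and north-east left until 60.0 min holds L at 69.9 %, level with its ceiling of 70.0 %.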